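Take one ratio to the board: from the beta run, φ = 0.399, the target at the plateau per coupling partner charged, read in a closed flask with 1 mM of initiator.

| flask | substrate | coupling partner | initiator | remark | time |
|---|---|---|---|---|---|
| gamma | 0.050 M | 0.20 M | 1 mM | run made earlier |  |
| delta | 0.050 M | 0.20 M | 0.50 mM | run made earlier |  |
| theta | 0.050 M | 0.20 M | 0.75 mM | run made earlier |  |
| beta | 0.050 M | 0.10 M | 1 mM | run made earlier |  |
| birch | 0.050 M | 0.200 M | 1.0 mM | one stirred flow tank at steady state, fed with the mixture as stated, mean residence time 20 h |  |
| ash | 0.050 M | 0.200 M | 1.0 mM | everything together in a closed stirred flask, run for 20 h | 20 h |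
| oak | 0.050 M (fed, over 16.0 h) | 0.200 M | 1.0 mM | a stirred flask in which substrate is dosed at a steady rate over 16.0 h without added volume, worked up at 20 h | 20 h |
| cedar | 0.050 M | 0.200 M (fed, over 16.0 h) | 1.0 mM | a stirred flask in which coupling partner is dosed at a steady rate over 16.0 h without added volume, worked up at 20 h | 20 h |

| run | time / h | target / % | substrate / % |
|---|---|---|---|
| gamma | 1.00 | 79.6 | 18.6 |
| gamma | 3.00 | 98.5 | 0.3 |
| gamma | 6.00 | 98.4 | 0.1 |
| gamma | 8.00 | 97.2 | 0.9 |
| gamma | 12.0 | 97.4 | 0.7 |
| delta | 2.50 | 96.2 | 1.1 |
| delta | 5.00 | 99.3 | 0.3 |
| delta | 8.00 | 98.1 | 0.1 |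
| delta | 10.0 | 98.0 | 0.6 |
| delta | 12.0 | 99.0 | 0.1 |
| theta | 1.00 | 69.7 | 27.9 |
| theta | 2.00 | 97.9 | 0.9 |
| theta | 3.00 | 97.9 | 0.3 |
| theta | 6.00 | 98.0 | 0 |
| theta | 12.0 | 97.7 | 1.4 |
| beta | 2.50 | 64.4 | 32.3 |
| beta | 5.00 | 75.8 | 19.0 |
| beta | 8.00 | 79.5 | 16.5 |
| beta | 10.0 | 80.3 | 16.0 |
| beta | 12.0 | 79.3 | 16.5 |

(each reading ± 0.5 percentage points)

- the stated concentrations are those of everything mixed, before any reaction; amounts are the same in each set-up
- the numbers in the tables scatter with a standard deviation of 0.5 percentage points
- the feed brings no volume worth counting
- the earlier runs were made in a closed, stirred flask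

1. the set-up with the highest amount of target at the outlet or at the end, in percent of the substrate put in ("none" if the first two lie within 2 percentage points) (birch / ash / oak / cedar / none)
2. amount of target at the outlet or at the end, in percent of the substrate put in, birch
3. amount of target at the outlet or at the end, in percent of the substrate put in, ash
4. amount of target at the outlet or at the end, in percent of the substrate put in, oak
5. amount of target at the outlet or at the end, in percent of the substrate put in, cedar

Why should a ratio read at 0.10 M of coupling partner serve at another charge? I assume that whatever carries the reaction holds a steady level at a given initiator charge, so that target forms at a rate proportional to coupling partner (pseudo-first-order). If any loss of coupling partner also goes with its first power, the two keep their proportion, and target scales with the charge for as long as substrate lasts.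

But the beta run stops with 16.5 % of substrate still there. Was that initiator or coupling partner? Coupling partner is not among the readings, so I leave that open; on the assumption above φ does not need the answer, provided the initiator charge is held. Ash has the same 1.0 mM.

So what of ash? Its substrate asks for 0.250 of the coupling partner charged, which is less than φ. The capacity φ·(coupling partner)/(substrate) is 159 %, so I expect substrate to be consumed in ash, with target near the late gamma readings, about 97.7 %.

And the other three? φ was read in a closed flask with everything mixed at the start, and birch, oak and cedar are not that, so I stake no number on them. Naming ash as best is my choice, not a reckoning.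

The forecast said 96 % for birch, 98 % for ash, 39 % for oak, 13 % for cedar and best none, holding that “the initiator dies”.

The flasks give 88.1 % for birch, 97.4 % for ash, 59.8 % for oak and 42.9 % for cedar, so the best is ash.

    initiator → 2 initiating radical (k = 1.50 × 10⁻⁴ s⁻¹)
    substrate + initiating radical → capped initiator + first chain carrier (k = 52000 M⁻¹ s⁻¹)
    coupling partner + first chain carrier → target + second chain carrier (k = 320 M⁻¹ s⁻¹)
    substrate + second chain carrier → by-product + first chain carrier (k = 390 M⁻¹ s⁻¹)
    2 first chain carrier → ended chains (k = 2.40 × 10⁶ M⁻¹ s⁻¹)
    coupling partner → decomposed reagent (k = 6.80 × 10⁻⁵ s⁻¹)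
    target → over-reaction product (k = 7.00 × 10⁻⁸ s⁻¹)

Ash, with its capacity of 159 % above the substrate charged, ends with 97.4 % target and 0 % substrate. Now the neighbouring flask: ash with the coupling partner cut to 0.050 M, the initiator and substrate unchanged. The same ratio gives a capacity of 39.9 %, below the substrate charged, so here substrate should remain. At 20.0 h that neighbouring flask holds 39.8 % target and 56.0 % substrate.

(The earlier runs and the new flask are simulated for substances that don't exist.)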